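**Strategy.** The route rests on cutting both aryl–carbon bonds of the CH2CH2 bridge that links C3 of the meta-phenylene (ring D) to C1 of catechol ring A. Because this bridge lies between two arene carbons, both of its carbons can be delivered as one acetylene unit. In a single operation a double Sonogashira coupling staples trimethylsilylacetylene first onto the ring D iodide and then, after fluoride unmasking, onto the ring A triflate, closing the 19-membered ring as a diarylalkyne. The precursor is an open A–O–B–CH2CH2–C–O–D chain, fully O-methylated, with an iodide on ring D and a triflate on ring A, assembled by Chan–Lam, SNAr and Wittig chemistry.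

Key step: step 9

Remarks on the chemistry:
- Ring lettering: ring A is the catechol ring bonded through oxygen to the para-phenylene ring B; ring C is the second catechol ring, joined to ring B by CH2CH2 and through oxygen to the meta-phenylene ring D.
- The target has no stereocentre. Alkene 11 is carried as an E/Z mixture because both isomers converge on reduction.
- The para-phenylene unit enters as methyl 4-fluorobenzoate (ester level), so the formyl group on ring A is the only aldehyde present when it is converted into the triflate.

Step 1
Reactants: 1 3-hydroxy-4,5-dimethoxybenzaldehyde; 2 3-iodophenylboronic acid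
Product: 3 3-(3-iodophenoxy)-4,5-dimethoxybenzaldehyde
Conditions: 2 (2 equiv), Cu(OAc)2 (0.5 equiv), pyridine, 4 Å MS, CH2Cl2, O2 (balloon), rt
Reagents that add atoms: none
Why: Chan–Lam oxidative O-arylation, in which the copper phenoxide takes the aryl group from boron and reductive elimination forms the C–O bond at room temperature, where the C–I bond is untouched and dioxygen returns copper to the divalent state.

Step 2
Reactants: 1 3-hydroxy-4,5-dimethoxybenzaldehyde; 4 methyl 4-fluorobenzoate
Product: 5 methyl 4-(5-formyl-2,3-dimethoxyphenoxy)benzoate
Conditions: K2CO3, DMF, 130 °C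
Reagents that add atoms: none
Why: Nucleophilic aromatic substitution (SNAr), in which the phenoxide of 1 adds para to the ester of 4 and the Meisenheimer complex expels fluoride, while the non-enolisable aldehyde is inert to carbonate.

Step 3
Reactants: 5 methyl 4-(5-formyl-2,3-dimethoxyphenoxy)benzoate
Product: 7 methyl 4-(5-hydroxy-2,3-dimethoxyphenoxy)benzoate, via aryl formate 6 (not isolated)
Conditions: mCPBA, CH2Cl2, 0 °C to rt; aq. Na2S2O3/NaHCO3 wash; then K2CO3 (cat.), MeOH, rt
Reagents that add atoms: meta-chloroperoxybenzoic acid (mCPBA), OOC(=O)c1cccc(Cl)c1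
Why: Baeyer–Villiger oxidation run as a Dakin-type sequence, in which the para-methoxy group makes the trioxygenated aryl ring migrate in preference to hydride and the resulting formate is removed by mild methanolysis that leaves the methyl ester unchanged.

Step 4
Reactants: 7 methyl 4-(5-hydroxy-2,3-dimethoxyphenoxy)benzoate
Product: 8 methyl 4-[2,3-dimethoxy-5-(trifluoromethylsulfonyloxy)phenoxy]benzoate
Conditions: Tf2O, pyridine, CH2Cl2, 0 °C
Reagents that add atoms: trifluoromethanesulfonic anhydride (Tf2O), O=S(=O)(OS(=O)(=O)C(F)(F)F)C(F)(F)F
Why: O-Sulfonylation of the only free hydroxyl group gives the aryl triflate under standard triflation conditions.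

Step 5
Reactants: 8 methyl 4-[2,3-dimethoxy-5-(trifluoromethylsulfonyloxy)phenoxy]benzoate
Product: 9 3-[4-(hydroxymethyl)phenoxy]-4,5-dimethoxyphenyl trifluoromethanesulfonate
Conditions: i-Bu2AlH (2.5 equiv), CH2Cl2, −78 to −20 °C; aq. KNaC4H4O6 (potassium sodium tartrate) work-up
Reagents that add atoms: none
Why: DIBAL-H ester reduction, in which hydride delivery to the carbonyl group at low temperature should be much faster than attack at the sulfur of an electron-rich aryl triflate.

Step 6
Reactants: 9 3-[4-(hydroxymethyl)phenoxy]-4,5-dimethoxyphenyl trifluoromethanesulfonate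
Product: 10 {4-[2,3-dimethoxy-5-(trifluoromethylsulfonyloxy)phenoxy]benzyl}triphenylphosphonium bromide
Conditions: PPh3·HBr, MeCN, reflux
Reagents that add atoms: triphenylphosphine hydrobromide, [Br-].c1ccc(cc1)[PH+](c1ccccc1)c1ccccc1
Why: Direct phosphonium salt formation from a benzylic alcohol, in which the para-aryloxybenzylic position ionises readily under HBr and is captured by PPh3, the aryl triflate being stable to acid.

Step 7
Reactants: 10 {4-[2,3-dimethoxy-5-(trifluoromethylsulfonyloxy)phenoxy]benzyl}triphenylphosphonium bromide; 3 3-(3-iodophenoxy)-4,5-dimethoxybenzaldehyde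
Product: 11 3-[4-[2-[3-(3-iodophenoxy)-4,5-dimethoxyphenyl]ethenyl]phenoxy]-4,5-dimethoxyphenyl trifluoromethanesulfonate (E/Z mixture)
Conditions: K2CO3, 18-crown-6 (cat.), CH2Cl2, reflux
Reagents that add atoms: none
Why: Wittig olefination of the semi-stabilised benzylic ylide under solid–liquid phase-transfer conditions, where carbonate is too weak a nucleophile to cleave the triflate and the alkene geometry is irrelevant because it is erased in step 8.

Step 8
Reactants: 11 3-[4-[2-[3-(3-iodophenoxy)-4,5-dimethoxyphenyl]ethenyl]phenoxy]-4,5-dimethoxyphenyl trifluoromethanesulfonate (E/Z mixture)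
Product: 12 3-[4-[2-[3-(3-iodophenoxy)-4,5-dimethoxyphenyl]ethyl]phenoxy]-4,5-dimethoxyphenyl trifluoromethanesulfonate
Conditions: TsNHNH2 (excess, in portions), NaOAc, DME/H2O, reflux
Reagents that add atoms: none
Why: Diimide reduction transfers two hydrogens concertedly to the C=C bond only, sparing the C–I and C–OTf bonds that hydrogenation over palladium would endanger.

Step 9
Reactants: 12 3-[4-[2-[3-(3-iodophenoxy)-4,5-dimethoxyphenyl]ethyl]phenoxy]-4,5-dimethoxyphenyl trifluoromethanesulfonate; 13 trimethylsilylacetylene
Product: 16 macrocyclic diarylalkyne tetramethyl ether (19-membered ring, C≡C between C3 of ring D and C1 of ring A), via silylalkyne triflate 14 (not isolated), via terminal alkyne triflate 15 (not isolated)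
Conditions: 13 (1.2 equiv), Pd(PPh3)4 (5 mol%), CuI (10 mol%), Et3N, DMF, 20 °C, Ar; argon sparge to remove excess 13; then syringe-pump addition over 12 h into Pd(PPh3)4 (10 mol%), CuI (10 mol%), CsF (3 equiv), H2O (5 equiv), Et3N/DMF, 80 °C, ca. 1 mM, Ar
Reagents that add atoms: none
Why: Zerovalent palladium inserts into the ring D C–I bond at room temperature while the ring A triflate stays intact, and transmetalation from the copper acetylide of 13 followed by reductive elimination gives silylalkyne 14. On slow addition to CsF the C–Si bond is cleaved, and the freed ethynyl group of 15 is joined to the triflate carbon by a second oxidative addition, transmetalation and reductive elimination sequence. The closest known reaction types are the one-pot Sonogashira/desilylation/Sonogashira synthesis of unsymmetrical diarylalkynes from trimethylsilylacetylene and two aryl electrophiles, and Sonogashira macrocyclisation to arylene–ethynylene rings. The 19-membered ring closes end to end by aryl–alkynyl reductive elimination from a 20-membered aryl(alkynyl)palladium chelate, the two diaryl ether hinges and the CH2CH2 tether letting the chain fold around the linear C≡C unit. The order of coupling is secured by the large oxidative-addition rate gap between iodide and triflate; cyclisation over oligomerisation is secured by unmasking the alkyne only as it enters a hot, highly dilute solution; oxidative alkyne dimerisation is suppressed by excluding oxygen; and the iodide ion released in the first stage should assist insertion into the electron-rich triflate. No stereocentre is formed.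

Step 10
Reactants: 16 macrocyclic diarylalkyne tetramethyl ether
Product: 17 macrocyclic tetramethyl ether with the saturated CH2CH2 bridge between rings D and A
Conditions: H2 (1 atm), Pd/C (10 wt%), EtOAc, rt
Reagents that add atoms: none
Why: Heterogeneous catalytic hydrogenation reduces the diarylalkyne fully to the CH2CH2 bridge, while aryl methyl ethers and diaryl ethers are inert and no benzylic C–O bond is present.

Step 11
Reactants: 17 macrocyclic tetramethyl ether
Product: 18 target bis(bibenzyl) tetraphenol CNP0511668.0
Conditions: BBr3 (8 equiv), CH2Cl2, −78 °C to rt; then H2O, under Ar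
Reagents that add atoms: none
Why: Lewis-acid ether cleavage with BBr3, in which bromide attacks the methyl carbon of each boron-complexed ArO–CH3 group, whereas the diaryl ether bonds offer no sp3 carbon and should survive.

Compound list
1 | 3-hydroxy-4,5-dimethoxybenzaldehyde | COc1cc(C=O)cc(O)c1OC | starting material
2 | 3-iodophenylboronic acid | OB(O)c1cccc(I)c1 | starting material
3 | 3-(3-iodophenoxy)-4,5-dimethoxybenzaldehyde | COc1cc(C=O)cc(Oc2cccc(I)c2)c1OC | intermediate
4 | methyl 4-fluorobenzoate | COC(=O)c1ccc(F)cc1 | starting material
5 | methyl 4-(5-formyl-2,3-dimethoxyphenoxy)benzoate | COC(=O)c1ccc(Oc2cc(C=O)cc(OC)c2OC)cc1 | intermediate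
6 | methyl 4-[5-(formyloxy)-2,3-dimethoxyphenoxy]benzoate (aryl formate) | COC(=O)c1ccc(Oc2cc(OC=O)cc(OC)c2OC)cc1 | intermediate
7 | methyl 4-(5-hydroxy-2,3-dimethoxyphenoxy)benzoate | COC(=O)c1ccc(Oc2cc(O)cc(OC)c2OC)cc1 | intermediate
8 | methyl 4-[2,3-dimethoxy-5-(trifluoromethylsulfonyloxy)phenoxy]benzoate | COC(=O)c1ccc(Oc2cc(OS(=O)(=O)C(F)(F)F)cc(OC)c2OC)cc1 | intermediate
9 | 3-[4-(hydroxymethyl)phenoxy]-4,5-dimethoxyphenyl trifluoromethanesulfonate | OCc1ccc(Oc2cc(OS(=O)(=O)C(F)(F)F)cc(OC)c2OC)cc1 | intermediate
10 | {4-[2,3-dimethoxy-5-(trifluoromethylsulfonyloxy)phenoxy]benzyl}triphenylphosphonium bromide | [Br-].COc1cc(OS(=O)(=O)C(F)(F)F)cc(Oc2ccc(C[P+](c3ccccc3)(c3ccccc3)c3ccccc3)cc2)c1OC | intermediate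
11 | 3-[4-[2-[3-(3-iodophenoxy)-4,5-dimethoxyphenyl]ethenyl]phenoxy]-4,5-dimethoxyphenyl trifluoromethanesulfonate (E/Z mixture, geometry not controlled) | COc1cc(OS(=O)(=O)C(F)(F)F)cc(Oc2ccc(C=Cc3cc(OC)c(OC)c(Oc4cccc(I)c4)c3)cc2)c1OC | intermediate
12 | 3-[4-[2-[3-(3-iodophenoxy)-4,5-dimethoxyphenyl]ethyl]phenoxy]-4,5-dimethoxyphenyl trifluoromethanesulfonate (acyclic aryl iodide aryl triflate) | COc1cc(OS(=O)(=O)C(F)(F)F)cc(c1OC)Oc1ccc(cc1)CCc1cc(OC)c(OC)c(c1)Oc1cccc(I)c1 | intermediate
13 | trimethylsilylacetylene | C[Si](C)(C)C#C | starting material
14 | silylalkyne triflate: 12 with the iodine replaced by a 2-(trimethylsilyl)ethynyl group | COc1cc(OS(=O)(=O)C(F)(F)F)cc(c1OC)Oc1ccc(cc1)CCc1cc(OC)c(OC)c(c1)Oc1cccc(c1)C#C[Si](C)(C)C | intermediate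
15 | terminal alkyne triflate: 12 with the iodine replaced by an ethynyl group | COc1cc(OS(=O)(=O)C(F)(F)F)cc(c1OC)Oc1ccc(cc1)CCc1cc(OC)c(OC)c(c1)Oc1cccc(c1)C#C | intermediate
16 | macrocyclic diarylalkyne tetramethyl ether (19-membered ring) | COc1cc2cc(c1OC)Oc1ccc(cc1)CCc1cc(OC)c(OC)c(c1)Oc1cccc(c1)C#C2 | intermediate
17 | macrocyclic tetramethyl ether with two CH2CH2 bridges | COc1cc2cc(c1OC)Oc1ccc(cc1)CCc1cc(OC)c(OC)c(c1)Oc1cccc(c1)CC2 | intermediate
18 | CNP0511668.0, macrocyclic bis(bibenzyl) tetraphenol | Oc1cc2cc(c1O)Oc1ccc(cc1)CCc1cc(O)c(O)c(c1)Oc1cccc(c1)CC2 | target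

Total step count: 11. Longest linear sequence: 10 steps (steps 2 to 11 from 1 and 4); step 1 supplies aldehyde 3 convergently at step 7.

Steps most likely to fail

Step 9. The unmasked alkyne may couple with the triflate of a second molecule and oligomerise, the alkyne may dimerise oxidatively, or fluoride may strip the triflate before the slow insertion into the electron-rich ring A takes place. The fallback sets out from 12 and forms the two bridge bonds and the ring in separate events. A double Stille coupling with Bu3SnCH=CH2 (Pd(PPh3)4, LiCl, dioxane, 100 °C) should replace both the iodide and the triflate by vinyl groups, giving the divinyl tetramethyl ether F1. Ring-closing metathesis with second-generation Grubbs catalyst at high dilution (toluene, 80 °C) should then give the macrocyclic stilbene tetramethyl ether F2 with loss of ethene. Hydrogenation of F2 under the conditions of step 10 rejoins the route at 17.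

Step 5. Hydride may attack the sulfonyl sulfur and remove the triflate, or the reduction may stall at the aldehyde stage. The fallback sets out from 7 and changes the order of events. LiAlH4 in THF at 0 °C should reduce the ester of the free phenol to 3-[4-(hydroxymethyl)phenoxy]-4,5-dimethoxyphenol F3. N-Phenylbis(trifluoromethanesulfonimide) with K2CO3 in THF should then sulfonylate only the phenol and not the benzylic alcohol, which rejoins the route at 9.

Step 1. Transmetalation at the hindered ortho-methoxy phenol may be slow, so that protodeboronation and homocoupling of the boronic acid consume the aryl donor. The fallback sets out from 1 and uses an aryl halide electrophile in place of the boronic acid. An Ullmann-type etherification with excess 1,3-diiodobenzene (CuI, picolinic acid, K3PO4, DMSO, 90 °C) should give 3 directly, the excess diiodide holding back double arylation. This detour rejoins the route at 3 and makes no compound outside the list (F0).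

Further compounds
F1 | step 9 | divinyl tetramethyl ether (12 with iodide and triflate both replaced by vinyl) | COc1cc(C=C)cc(c1OC)Oc1ccc(cc1)CCc1cc(OC)c(OC)c(c1)Oc1cccc(C=C)c1
F2 | step 9 | macrocyclic stilbene tetramethyl ether (alkene geometry not controlled) | COc1cc2cc(c1OC)Oc1ccc(cc1)CCc1cc(OC)c(OC)c(c1)Oc1cccc(c1)C=C2
F3 | step 5 | 3-[4-(hydroxymethyl)phenoxy]-4,5-dimethoxyphenol | OCc1ccc(Oc2cc(O)cc(OC)c2OC)cc1
F0 | step 1 | none | none
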